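(The earlier runs and the new flask are simulated for substances that don't exist; noise was put on by code.)

In a one-step world, free monomer M passes into monomer in chains U and stays there, so M + U holds at 100 % of the charge.

| flask | free monomer | transfer agent | initiator | remark | time |
|---|---|---|---|---|---|
| elm | 0.050 M | 0.50 mM | 0.42 mM | run made earlier |  |
| alder | 0.050 M | 0.50 mM | 0.99 mM | run made earlier |  |
| oak | 0.050 M | 0.50 mM | 2.9 mM | run made earlier |  |
| grey | 0.050 M | 0.500 mM | 0.40 mM |  | 3.0 d |
| ochre | 0.050 M | 0.500 mM | 0.80 mM |  | 3.0 d |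
| red | 0.050 M | 0.500 mM | 1.5 mM |  | 3.0 d |
| teal | 0.050 M | 0.500 mM | 3.0 mM |  | 3.0 d |

| run | time / h | monomer in chains / % | free monomer / % |
|---|---|---|---|
| elm | 3.00 | 0 | 99.7 |
| elm | 10.0 | 2.1 | 95.5 |
| elm | 15.0 | 5.4 | 94.3 |
| elm | 25.0 | 7.1 | 90.1 |
| elm | 40.0 | 16.4 | 84.5 |
| alder | 3.00 | 0.8 | 100.2 |
| alder | 10.0 | 5.3 | 94.8 |
| alder | 15.0 | 10.1 | 89.1 |
| alder | 25.0 | 17.7 | 80.6 |
| alder | 40.0 | 29.6 | 64.3 |
| oak | 3.00 | 2.3 | 100.3 |
| oak | 10.0 | 10.4 | 88.5 |
| oak | 15.0 | 19.1 | 76.4 |
| oak | 25.0 | 32.9 | 58.1 |
| oak | 40.0 | 45.4 | 29.3 |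

(standard deviation of a reading: 1 percentage point)

- "hardly changes" means that all values lie within two and a half points (for a concentration: within two and a half percent of the largest)

- amount of monomer in chains at the end, in percent of the free monomer charged for grey, ochre, red, teal, in this order
- how the row runs (rises all the way / rises, then falls / falls all the way / hardly changes / falls, then rises)

The oak run leaves that world. There M + U falls short by 4.5 percentage points at 15.0 h, 9 points at 25.0 h and 25 points at 40.0 h. The gap widens faster late than early while M falls, so I charge it to U: a second step takes monomer out of chains. You can then read two pseudo-first-order times from oak over the last interval, the feed time τ_f of M and the loss time τ_l of U, using mean U and the growth of the gap: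

τ_f = Δt / ln(M before / M after) = 21.9 h

τ_l = Δt · mean U / gap growth = 36.0 h

U stops gaining when M/τ_f = U/τ_l, that is at U/M = 1.64, and this crest ratio ρ = τ_l/τ_f is what I carry.

Oak at 40.0 h has a read U/M = 1.55, close to ρ, so I take teal, charged near oak, as reaching its crest before the end. As my estimate for teal, I continue from oak's last reading with these two times for d = 32.0 h:

U = U₀ e^(−d/τ_l) + M₀ τ_l/(τ_f − τ_l) · (e^(−d/τ_f) − e^(−d/τ_l)) = 32.1 %

Alder, on its last slope, reaches 55.0 %, more than that, and its initiator lies between ochre's and red's. So I expect the row to rise, then fall.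

The forecast gives 28 %, 40 %, 48 % and 54 %, rises all the way, and says “The row still rises, but with shrinking steps.”

The flasks give 21.3 %, 44.9 %, 57.9 % and 40.2 %: rises, then falls.

    2 initiator ⇌ resting dimer, settled at all times (K = 550 M⁻¹)
    initiator + monomer in chains → initiator + over-reaction product (k = 0.450 M⁻¹ min⁻¹)
    free monomer + initiator → living end + monomer in chains (k = 0.0180 M⁻¹ min⁻¹)
    free monomer + living end → monomer in chains + living end, rate k4*[living end]*[free monomer] (k = 0.860 M⁻¹ min⁻¹)
    living end + transfer agent → dead chain (kL = 3.90 M⁻¹ min⁻¹)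

Teal holds 55.2 % as over-reaction product at 3.00 d, and its U stands at 40.2 % against my 32.1 %. Its U/M there is 8.80, above the ρ read from oak, and its U has come down from 44.9 % at 1.50 d. Ochre stands at U/M = 0.927, below the ρ read from oak, and its U stands at 71.9 % at 30.0 d.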